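All runs come from a simulation from invented constants; noise was put on by code.

3 questions stand for this flask, and the earlier runs are what I am examined on.

| flask | E | D | L | remark | time |
|---|---|---|---|---|---|
| blue | 1.5 M | 0.25 equiv | 5 mol% | run made earlier |  |
| amber | 1.5 M | 0.38 equiv | 5 mol% | run made earlier |  |
| ochre | 0.75 M | 0.50 equiv | 5 mol% | run made earlier |  |
| flask | 1.5 M | 0.500 equiv | 5 mol% |  | 50 h |

| run | time / h | J / % | G / % |
|---|---|---|---|
| blue | 2.50 | 0 | 2 |
| blue | 8.00 | 0 | 2 |
| blue | 15.0 | 6 | 8 |
| blue | 20.0 | 2 | 14 |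
| blue | 30.0 | 5 | 15 |
| blue | 40.0 | 2 | 20 |
| blue | 48.0 | 9 | 23 |
| amber | 4.00 | 0 | 1 |
| amber | 6.00 | 4 | 3 |
| amber | 10.0 | 0 | 6 |
| amber | 15.0 | 3 | 9 |
| amber | 20.0 | 4 | 8 |
| amber | 30.0 | 3 | 13 |
| amber | 48.0 | 7 | 25 |
| ochre | 4.00 | 0 | 0 |
| ochre | 8.00 | 0 | 6 |
| ochre | 15.0 | 1 | 9 |
| ochre | 25.0 | 3 | 7 |
| ochre | 48.0 | 6 | 15 |

(scatter of a reading: 2 percentage points)

- ratio of J to G at 80 min
- ratio of J to G at 50 h
- which of J and G there is more of at 50 h

- the numbers in the tables scatter by 2 percentage points (one standard deviation)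

What do you read first? The blue and amber runs, since they share the flask's [E] at the start.

Why not the totals? A total mixes old J with new J. I want J gained per G gained between two readings, the selectivity of that stretch: the late increment ratio 0.226, pooled over both runs from 15.0 h to 48.0 h. Up to 15.0 h the same two runs give 0.529.

Isn't that noise? It may be. The gain in J is a sum of 4 readings, each scattering by 2 percentage points, so the ratio is weak. Still, the comparison points one way: in these two runs the first stretch yielded more J per G than the later one, so I read [J]/[G] as falling with time.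

And at 80 min? Nothing is read there. The earliest blue reading comes at 2.50 h, and its G of 2% equals the scatter. I commit to 0.529 or higher.

At 50 h? The pooled total of the same two runs at 48.0 h reads 0.333, and their late gains read lower, so I expect a value below that, drifting towards 0.226, with G ahead.

The forecast gives 0.28 at 80 min and 0.33 at 50 h, with G ahead, on “parallel formation at a nearly constant ratio”, whereas my ratio falls.

The flask gives 1.54 at 80 min and 0.218 at 50 h, with G ahead.

    E ⇌ D (K = 9.40, k = 0.571 h⁻¹)
    L + D → L + G (k = 1.22 M⁻¹ h⁻¹)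
    E + L → L + J (k = 2.02 M⁻¹ h⁻¹)
    2 E → X (k = 8.57 × 10⁻⁵ M⁻¹ h⁻¹)
    2 L ⇌ Q, settled at all times (K = 1380 M⁻¹)

In this flask J and G stood level at 2.60 h, and at 50.0 h they stood at 5.04% and 23.1%. Between 25.0 h and 50.0 h this flask gained J and G in the ratio 0.175, its increment ratio for that stretch. The neighbour flask with 12 mol% of L ended with G at 33.1%, and its ratio was 0.221. Carrying that extra G over this flask's J at 0.226 gives 7.30%, and the neighbour flask holds J at 7.32%.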